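**Plan**

- Cuts, in retrosynthetic order: C11=C12 (Wittig, then saturation); the C9–C10 bond of the cyclohexene ring, traced back to a C11–C10 bond; C5–C10 and C6–C7 together; C10=C11; the C4–CH2O bond.
- Feature used: C9 is quaternary and carries a methyl and the single carbon C11 that leaves the ring system. So the ring C5–C6–C7–C8–C9–C10 can be the contracted form of the seven-membered ring C5–C6–C7–C8–C9–C11–C10: its C9(Me)–C11 epoxide opens at tertiary C9, C10 shifts from C11 to C9, and C11 becomes the aldehyde.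
- That seven-membered ring has C5=C6 and C9=C11 in a 1,4-relation across C10, the pattern of a Rh(I) [5+2] cycloaddition of an alkyne (C5≡C6) with a vinylcyclopropane (C10=C11–C9, ring C9/C8/C7); the tether C1–C4 closes the cyclohexane ring in the same step.
- Forward: tether fragment (steps 1–7) and cyclopropane fragment (8–9) are joined by olefination (10); [5+2] builds both rings (11); epoxidation (12); ring contraction (13); side chain by Wittig/reduction (14–17); deprotection and acetylation (18–19).
- Stereochemistry: C4 from a Sharpless epoxide and a stereospecific 1,2-shift; C8 from a ligand-controlled cyclopropanation; C10 from the stereospecific [5+2]; C9 from face-selective epoxidation and anti migration; C13 from methyl hydrogen (R)-3-methylglutarate.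

Key step: step 13

Remark: the carbons of all intermediates carry the halimane numbers of the target (C17 = methyl on C8, C18 = CH2O carbon on C4, C19 = methyl on C4, C20 = methyl on C9); the target is read from the SMILES as (4R,8S,9R,10S,13R).

**Route**

Step 1
Reactants: 1 6-chlorohex-1-yne
Product: 4 (2E)-7-chloro-3-methylhept-2-en-1-ol, via alkenylalane 2 (not isolated), via lithium alkenylalanate 3 (not isolated)
Conditions: Me3Al, Cp2ZrCl2 (20 mol %), CH2Cl2, 0 °C to rt; n-BuLi, THF, −78 °C; (CH2O)n, −78 °C to rt; aq. HCl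
Reagents that add atoms: trimethylaluminium C[Al](C)C; paraformaldehyde (as formaldehyde) C=O
Why: Negishi zirconium-catalysed carboalumination adds methyl and aluminium syn across the terminal alkyne (methyl on the internal carbon), and the derived alanate is hydroxymethylated with retention, which should give the (E)-allylic alcohol that already holds C18, C5, C4 with its methyl, C3–C1 and C10 as the chloride.

Step 2
Reactants: 4 (2E)-7-chloro-3-methylhept-2-en-1-ol
Product: 5 [(2S,3S)-3-(4-chlorobutyl)-3-methyloxiran-2-yl]methanol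
Conditions: Ti(OiPr)4 (10 mol %), L-(+)-diethyl tartrate (12 mol %), t-BuOOH, 4 Å MS, CH2Cl2, −20 °C
Reagents that add atoms: tert-butyl hydroperoxide CC(C)(C)OO
Why: Sharpless asymmetric epoxidation of a geraniol-type (E)-3-methylalk-2-en-1-ol with the L-(+)-tartrate should deliver oxygen to the face that gives the (2S,3S)-epoxide, which holds the configuration later transferred to C4.

Step 3
Reactants: 5 [(2S,3S)-3-(4-chlorobutyl)-3-methyloxiran-2-yl]methanol
Product: 6 tert-butyl{[(2S,3S)-3-(4-chlorobutyl)-3-methyloxiran-2-yl]methoxy}dimethylsilane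
Conditions: TBSCl, imidazole, DMF, rt
Reagents that add atoms: tert-butyldimethylsilyl chloride CC(C)(C)[Si](C)(C)Cl
Why: Routine silylation of the primary alcohol; the silyloxymethyl group is the migrating group of the next step and the protected C18 oxygen for the rest of the route.

Step 4
Reactants: 6 tert-butyl{[(2S,3S)-3-(4-chlorobutyl)-3-methyloxiran-2-yl]methoxy}dimethylsilane
Product: 7 (2S)-2-{[(tert-butyldimethylsilyl)oxy]methyl}-6-chloro-2-methylhexanal
Conditions: MABR [MeAl(OAr)2, Ar = 4-bromo-2,6-di-tert-butylphenyl, from Me3Al and ArOH] (2 equiv), CH2Cl2, −78 °C; aq. HCl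
Reagents that add atoms: none
Why: Meinwald-type rearrangement of a 2,3-epoxy silyl ether with a bulky aluminium aryloxide: the epoxide opens at the tertiary carbon and the CH2OSi group shifts anti to the breaking C–O bond (inversion), so the epoxide chirality should be transferred to the quaternary C4 (CH3, CH2OTBS, CHO, chain).

Step 5
Reactants: 7 (2S)-2-{[(tert-butyldimethylsilyl)oxy]methyl}-6-chloro-2-methylhexanal
Product: 8 tert-butyl{[(2R)-6-chloro-2-ethynyl-2-methylhexyl]oxy}dimethylsilane
Conditions: dimethyl (1-diazo-2-oxopropyl)phosphonate, K2CO3, MeOH, 0 °C to rt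
Reagents that add atoms: dimethyl (1-diazo-2-oxopropyl)phosphonate COP(=O)(OC)C(=[N+]=[N-])C(C)=O
Why: Ohira–Bestmann (Seyferth–Gilbert) homologation of a non-enolisable aldehyde under mild carbonate conditions should give the terminal alkyne C5≡C6 without touching C4 (the descriptor changes only because of the priority rules).

Step 6
Reactants: 8 tert-butyl{[(2R)-6-chloro-2-ethynyl-2-methylhexyl]oxy}dimethylsilane
Product: 9 5-{[(5R)-5-{[(tert-butyldimethylsilyl)oxy]methyl}-5-methylhept-6-yn-1-yl]sulfanyl}-1-phenyl-1H-tetrazole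
Conditions: 1-phenyl-1H-tetrazole-5-thiol, K2CO3, NaI (cat.), DMF, 60 °C
Reagents that add atoms: 1-phenyl-1H-tetrazole-5-thiol Sc1nnnn1-c1ccccc1
Why: SN2 thioetherification of the primary chloride (iodide catalysis) by the soft tetrazolethiolate should leave the alkyne and the silyl ether untouched.

Step 7
Reactants: 9 5-{[(5R)-5-{[(tert-butyldimethylsilyl)oxy]methyl}-5-methylhept-6-yn-1-yl]sulfanyl}-1-phenyl-1H-tetrazole
Product: 10 5-{[(5R)-5-{[(tert-butyldimethylsilyl)oxy]methyl}-5-methylhept-6-yn-1-yl]sulfonyl}-1-phenyl-1H-tetrazole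
Conditions: (NH4)6Mo7O24·4H2O (cat.), 30% H2O2, EtOH, 0 °C to rt
Reagents that add atoms: hydrogen peroxide OO
Why: Molybdate-catalysed peroxide oxidation takes the sulfide to the sulfone needed for the Julia–Kocienski olefination; alkyne and neopentyl silyl ether should be inert.

Step 8
Reactants: 11 (2E)-2-methylbut-2-en-1-ol (tiglyl alcohol)
Product: 12 [(1S,2S)-1,2-dimethylcyclopropyl]methanol
Conditions: Et2Zn, CH2I2, DME, (4R,5R)-2-butyl-N,N,N',N'-tetramethyl-1,3,2-dioxaborolane-4,5-dicarboxamide (1.2 equiv), CH2Cl2, −10 °C to rt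
Reagents that add atoms: diiodomethane ICI
Why: Simmons–Smith cyclopropanation of the allylic alcohol directed by the chiral dioxaborolane (Charette conditions) is stereospecific for the (E)-alkene (the two methyls end up cis), and the (4R,5R)-ligand should give the (1S,2S)-cyclopropane, which fixes C8.

Step 9
Reactants: 12 [(1S,2S)-1,2-dimethylcyclopropyl]methanol
Product: 13 (1S,2S)-1,2-dimethylcyclopropane-1-carbaldehyde (volatile, used as a solution)
Conditions: TEMPO (10 mol %), PhI(OAc)2, CH2Cl2, rt
Reagents that add atoms: none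
Why: Nitroxyl-catalysed oxidation of the primary alcohol stops at the aldehyde, which has no α-hydrogen and cannot epimerise.

Step 10
Reactants: 10 5-{[(5R)-5-{[(tert-butyldimethylsilyl)oxy]methyl}-5-methylhept-6-yn-1-yl]sulfonyl}-1-phenyl-1H-tetrazole; 13 (1S,2S)-1,2-dimethylcyclopropane-1-carbaldehyde
Product: 15 tert-butyl{[(2R,6E)-7-[(1S,2S)-1,2-dimethylcyclopropyl]-2-ethynyl-2-methylhept-6-en-1-yl]oxy}dimethylsilane, via potassium sulfonyl carbanion 14 (not isolated)
Conditions: KHMDS (1.05 equiv), DME, −60 °C; then 13, −60 °C to rt; aq. NH4Cl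
Reagents that add atoms: none
Why: Julia–Kocienski olefination of a 1-phenyltetrazolyl sulfone with an α-quaternary aldehyde under potassium/DME conditions should give the (E)-alkene C10=C11 by Smiles rearrangement and elimination; the sulfone CH2 is more acidic than the alkyne C–H.

Step 11
Reactants: 15 tert-butyl{[(2R,6E)-7-[(1S,2S)-1,2-dimethylcyclopropyl]-2-ethynyl-2-methylhept-6-en-1-yl]oxy}dimethylsilane
Product: 16 tert-butyl{[(1R,4aS,7S)-1,6,7-trimethyl-2,3,4,4a,7,8-hexahydro-1H-benzo[7]annulen-1-yl]methoxy}dimethylsilane (halimane locants: 4R,8S,10S; double bonds C5=C6 and C9=C11)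
Conditions: [Rh(CO)2Cl]2 (5 mol %), toluene (0.02 M), 110 °C
Reagents that add atoms: none
Why: Rh(I)-catalysed intramolecular [5+2] cycloaddition of the vinylcyclopropane with the tethered alkyne should form C5–C10 (closing the cyclohexane ring through the four-carbon tether) and, after cleavage of the less substituted cyclopropane bond C9–C7, C6–C7 (closing the cycloheptadiene); since the cleaved bond and the alkene face that bonds to C5 lie on the same side of the (E)-vinylcyclopropane, C10 is set relative to C8 (H-8 and H-10 cis) and independently of C4.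

Step 12
Reactants: 16 tert-butyl{[(1R,4aS,7S)-1,6,7-trimethyl-2,3,4,4a,7,8-hexahydro-1H-benzo[7]annulen-1-yl]methoxy}dimethylsilane
Product: 17 the 9,11-epoxide of 16 with the oxygen on the face of H-8 and H-10 (halimane locants: 4R,8S,9R,10R,11S)
Conditions: mCPBA (1.0 equiv), NaHCO3, CH2Cl2, −20 °C
Reagents that add atoms: 3-chloroperbenzoic acid OOC(=O)c1cccc(Cl)c1
Why: Prilezhaev epoxidation; of the two trisubstituted double bonds C9=C11 is the open one (C5=C6 is flanked by the quaternary C4 and its CH2OTBS group), and both of its allylic substituents (C17 on C8, C1 on C10) sit on one face, so the oxygen should enter from the face of H-8 and H-10 and set C9 and C11.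

Step 13
Reactants: 17 the 9,11-epoxide of 16 (4R,8S,9R,10R,11S)
Product: 18 (1R,2S,5R,8aR)-5-{[(tert-butyldimethylsilyl)oxy]methyl}-1,2,5-trimethyl-1,2,3,5,6,7,8,8a-octahydronaphthalene-1-carbaldehyde (halimane locants: 4R,8S,9R,10R; C11 = CHO)
Conditions: MABR [MeAl(OAr)2, Ar = 4-bromo-2,6-di-tert-butylphenyl, from Me3Al and ArOH] (2 equiv), CH2Cl2, −78 to −40 °C; aq. HCl
Reagents that add atoms: none
Why: The aluminium Lewis acid binds the epoxide oxygen, the C9–O bond ionises at the tertiary carbon, and the ring bond C11–C10 shifts to C9 anti to the leaving oxygen while C11–O collapses to the aldehyde, so the seven-membered ring C5–C6–C7–C8–C9–C11–C10 contracts to the six-membered ring C5–C6–C7–C8–C9–C10. The closest known reaction type is the Meinwald rearrangement of trisubstituted epoxides to α-quaternary aldehydes with bulky aluminium aryloxides, including the ring contraction of 1-methylcycloalkene oxides (step 4 uses the same reagent class). The ring is closed by a suprafacial 1,2-alkyl shift and not by a cyclisation, and the migrating C10 keeps its configuration. C9 is the only new stereocentre and is fixed by the epoxide face, because C10 enters anti to the oxygen; this places the formyl carbon C11 cis to H-10 and the C9 methyl cis to the C8 methyl. The step needs the C–C shift to win over the 1,2-hydride shift from C11 and over capture of the C9 cation by C5=C6; the allylic, secondary nature of C10, the strain released on going from the seven- to the six-membered ring and the bulky, non-nucleophilic Lewis acid at low temperature should secure this.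

Step 14
Reactants: 19 methyl hydrogen (R)-3-methylglutarate [(3R)-5-methoxy-3-methyl-5-oxopentanoic acid]
Product: 20 methyl (3S)-4-bromo-3-methylbutanoate
Conditions: Ag(phen)2OTf (2.5 mol %), dibromoisocyanuric acid (0.8 equiv), 1,2-dichloroethane, rt
Reagents that add atoms: dibromoisocyanuric acid O=C1NC(=O)N(Br)C(=O)N1Br
Why: Silver-catalysed radical decarboxylative bromination (Hunsdiecker type) of the primary acid; the stereocentre (later C13) is next to, not at, the radical carbon and should be kept.

Step 15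
Reactants: 20 methyl (3S)-4-bromo-3-methylbutanoate
Product: 21 [(2S)-4-methoxy-2-methyl-4-oxobutyl]triphenylphosphonium bromide
Conditions: PPh3, MeCN, reflux
Reagents that add atoms: triphenylphosphine c1ccc(cc1)P(c1ccccc1)c1ccccc1
Why: SN2 quaternisation of triphenylphosphine by the primary bromide, slow because of the β-branch but not otherwise problematic.

Step 16
Reactants: 18 (1R,2S,5R,8aR)-5-{[(tert-butyldimethylsilyl)oxy]methyl}-1,2,5-trimethyl-1,2,3,5,6,7,8,8a-octahydronaphthalene-1-carbaldehyde; 21 [(2S)-4-methoxy-2-methyl-4-oxobutyl]triphenylphosphonium bromide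
Product: 23 methyl (3S,4Z)-5-[(1S,2S,5R,8aS)-5-{[(tert-butyldimethylsilyl)oxy]methyl}-1,2,5-trimethyl-1,2,3,5,6,7,8,8a-octahydronaphthalen-1-yl]-3-methylpent-4-enoate, via phosphonium ylide 22 (not isolated)
Conditions: NaHMDS (1.0 equiv), THF, −78 to 0 °C; then 18, −78 °C to rt
Reagents that add atoms: none
Why: Wittig olefination of the neopentyl aldehyde with the non-stabilised ylide joins C11 to C12 (mainly Z, which is irrelevant after step 17); C13 comes from the chiral pool and is not touched.

Step 17
Reactants: 23 methyl (3S,4Z)-5-[(1S,2S,5R,8aS)-5-{[(tert-butyldimethylsilyl)oxy]methyl}-1,2,5-trimethyl-1,2,3,5,6,7,8,8a-octahydronaphthalen-1-yl]-3-methylpent-4-enoate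
Product: 24 methyl (3R)-5-[(1R,2S,5R,8aS)-5-{[(tert-butyldimethylsilyl)oxy]methyl}-1,2,5-trimethyl-1,2,3,5,6,7,8,8a-octahydronaphthalen-1-yl]-3-methylpentanoate
Conditions: TsNHNH2, NaOAc, THF/H2O, reflux
Reagents that add atoms: none
Why: Diimide transfers H2 to the 1,2-disubstituted C11=C12 bond and should leave the hindered trisubstituted C5=C6 bond alone.

Step 18
Reactants: 24 methyl (3R)-5-[(1R,2S,5R,8aS)-5-{[(tert-butyldimethylsilyl)oxy]methyl}-1,2,5-trimethyl-1,2,3,5,6,7,8,8a-octahydronaphthalen-1-yl]-3-methylpentanoate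
Product: 26 (3R)-5-[(1R,2S,5R,8aS)-5-(hydroxymethyl)-1,2,5-trimethyl-1,2,3,5,6,7,8,8a-octahydronaphthalen-1-yl]-3-methylpentanoic acid, via silyl ether acid 25 (not isolated)
Conditions: LiOH·H2O, THF/H2O, 40 °C; then 3 M HCl to pH 1, rt
Reagents that add atoms: lithium hydroxide [Li+].[OH-]
Why: Saponification of the methyl ester, followed in the same flask by acid hydrolysis of the primary silyl ether; the trisubstituted alkene should tolerate dilute aqueous acid at room temperature.

Step 19
Reactants: 26 (3R)-5-[(1R,2S,5R,8aS)-5-(hydroxymethyl)-1,2,5-trimethyl-1,2,3,5,6,7,8,8a-octahydronaphthalen-1-yl]-3-methylpentanoic acid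
Product: 27 (3R)-5-[(1R,2S,5R,8aS)-5-(acetoxymethyl)-1,2,5-trimethyl-1,2,3,5,6,7,8,8a-octahydronaphthalen-1-yl]-3-methylpentanoic acid (target)
Conditions: Ac2O, pyridine, DMAP (cat.), CH2Cl2, rt; then aq. NaHCO3, then acidification
Reagents that add atoms: acetic anhydride CC(=O)OC(C)=O
Why: Acylation of the primary neopentyl alcohol; any mixed anhydride formed at the carboxylic acid is hydrolysed during the aqueous work-up.

**Compound list**

1 | 6-chlorohex-1-yne | C#CCCCCCl | starting material
2 | (E)-(6-chloro-2-methylhex-1-en-1-yl)dimethylalane | C[Al](C)/C=C(\C)CCCCCl | intermediate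
3 | lithium butyl[(E)-6-chloro-2-methylhex-1-en-1-yl]dimethylalanate | [Li+].CCCC[Al-](C)(C)/C=C(\C)CCCCCl | intermediate
4 | (2E)-7-chloro-3-methylhept-2-en-1-ol | OC/C=C(\C)CCCCCl | intermediate
5 | [(2S,3S)-3-(4-chlorobutyl)-3-methyloxiran-2-yl]methanol | OC[C@@H]1O[C@@]1(C)CCCCCl | intermediate
6 | tert-butyl{[(2S,3S)-3-(4-chlorobutyl)-3-methyloxiran-2-yl]methoxy}dimethylsilane | CC(C)(C)[Si](C)(C)OC[C@@H]1O[C@@]1(C)CCCCCl | intermediate
7 | (2S)-2-{[(tert-butyldimethylsilyl)oxy]methyl}-6-chloro-2-methylhexanal | O=C[C@](C)(CO[Si](C)(C)C(C)(C)C)CCCCCl | intermediate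
8 | tert-butyl{[(2R)-6-chloro-2-ethynyl-2-methylhexyl]oxy}dimethylsilane | C#C[C@](C)(CO[Si](C)(C)C(C)(C)C)CCCCCl | intermediate
9 | 5-{[(5R)-5-{[(tert-butyldimethylsilyl)oxy]methyl}-5-methylhept-6-yn-1-yl]sulfanyl}-1-phenyl-1H-tetrazole | C#C[C@](C)(CO[Si](C)(C)C(C)(C)C)CCCCSc1nnnn1-c1ccccc1 | intermediate
10 | 5-{[(5R)-5-{[(tert-butyldimethylsilyl)oxy]methyl}-5-methylhept-6-yn-1-yl]sulfonyl}-1-phenyl-1H-tetrazole | C#C[C@](C)(CO[Si](C)(C)C(C)(C)C)CCCCS(=O)(=O)c1nnnn1-c1ccccc1 | intermediate
11 | (2E)-2-methylbut-2-en-1-ol | C/C=C(\C)CO | starting material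
12 | [(1S,2S)-1,2-dimethylcyclopropyl]methanol (methyls cis) | OC[C@@]1(C)C[C@@H]1C | intermediate
13 | (1S,2S)-1,2-dimethylcyclopropane-1-carbaldehyde | O=C[C@@]1(C)C[C@@H]1C | intermediate
14 | potassium salt of the α-sulfonyl carbanion of 10 | [K+].C#C[C@](C)(CO[Si](C)(C)C(C)(C)C)CCC[CH-]S(=O)(=O)c1nnnn1-c1ccccc1 | intermediate
15 | tert-butyl{[(2R,6E)-7-[(1S,2S)-1,2-dimethylcyclopropyl]-2-ethynyl-2-methylhept-6-en-1-yl]oxy}dimethylsilane | C#C[C@](C)(CO[Si](C)(C)C(C)(C)C)CCC/C=C/[C@@]1(C)C[C@@H]1C | intermediate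
16 | tert-butyl{[(1R,4aS,7S)-1,6,7-trimethyl-2,3,4,4a,7,8-hexahydro-1H-benzo[7]annulen-1-yl]methoxy}dimethylsilane (H-8 and H-10 cis) | CC(C)(C)[Si](C)(C)OC[C@]1(C)CCC[C@H]2C=C(C)[C@@H](C)CC=C12 | intermediate
17 | 9,11-epoxide of 16, oxygen on the face of H-8 and H-10 (halimane locants 4R,8S,9R,10R,11S) | CC(C)(C)[Si](C)(C)OC[C@]1(C)CCC[C@H]2[C@@H]3O[C@]3(C)[C@@H](C)CC=C12 | intermediate
18 | (1R,2S,5R,8aR)-5-{[(tert-butyldimethylsilyl)oxy]methyl}-1,2,5-trimethyl-1,2,3,5,6,7,8,8a-octahydronaphthalene-1-carbaldehyde | CC(C)(C)[Si](C)(C)OC[C@]1(C)CCC[C@@H]2C1=CC[C@H](C)[C@@]2(C)C=O | intermediate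
19 | methyl hydrogen (R)-3-methylglutarate | COC(=O)C[C@H](C)CC(=O)O | starting material
20 | methyl (3S)-4-bromo-3-methylbutanoate | COC(=O)C[C@H](C)CBr | intermediate
21 | [(2S)-4-methoxy-2-methyl-4-oxobutyl]triphenylphosphonium bromide | [Br-].COC(=O)C[C@H](C)C[P+](c1ccccc1)(c1ccccc1)c1ccccc1 | intermediate
22 | methyl (3S)-3-methyl-4-(triphenyl-λ5-phosphanylidene)butanoate | COC(=O)C[C@H](C)C=P(c1ccccc1)(c1ccccc1)c1ccccc1 | intermediate
23 | methyl (3S,4Z)-5-[(1S,2S,5R,8aS)-5-{[(tert-butyldimethylsilyl)oxy]methyl}-1,2,5-trimethyl-1,2,3,5,6,7,8,8a-octahydronaphthalen-1-yl]-3-methylpent-4-enoate | CC(C)(C)[Si](C)(C)OC[C@]1(C)CCC[C@@H]2C1=CC[C@H](C)[C@@]2(C)/C=C\[C@@H](C)CC(=O)OC | intermediate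
24 | methyl (3R)-5-[(1R,2S,5R,8aS)-5-{[(tert-butyldimethylsilyl)oxy]methyl}-1,2,5-trimethyl-1,2,3,5,6,7,8,8a-octahydronaphthalen-1-yl]-3-methylpentanoate | CC(C)(C)[Si](C)(C)OC[C@]1(C)CCC[C@@H]2C1=CC[C@H](C)[C@@]2(C)CC[C@@H](C)CC(=O)OC | intermediate
25 | (3R)-5-[(1R,2S,5R,8aS)-5-{[(tert-butyldimethylsilyl)oxy]methyl}-1,2,5-trimethyl-1,2,3,5,6,7,8,8a-octahydronaphthalen-1-yl]-3-methylpentanoic acid | CC(C)(C)[Si](C)(C)OC[C@]1(C)CCC[C@@H]2C1=CC[C@H](C)[C@@]2(C)CC[C@@H](C)CC(=O)O | intermediate
26 | (3R)-5-[(1R,2S,5R,8aS)-5-(hydroxymethyl)-1,2,5-trimethyl-1,2,3,5,6,7,8,8a-octahydronaphthalen-1-yl]-3-methylpentanoic acid | OC[C@]1(C)CCC[C@@H]2C1=CC[C@H](C)[C@@]2(C)CC[C@@H](C)CC(=O)O | intermediate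
27 | (3R)-5-[(1R,2S,5R,8aS)-5-(acetoxymethyl)-1,2,5-trimethyl-1,2,3,5,6,7,8,8a-octahydronaphthalen-1-yl]-3-methylpentanoic acid | CC(=O)OC[C@]1(C)CCC[C@@H]2C1=CC[C@H](C)[C@@]2(C)CC[C@@H](C)CC(=O)O | target

**Step count and risks**

Total: 19 steps. Longest linear sequence: 15 steps (1–7, 10–13, 16–19).

Steps most likely to fail:

1. Step 11. The cycloaddition may be too slow for a tether that closes a six-membered ring with an alkyne shielded by the quaternary C4, so that alkyne oligomerisation or isomerisation of the vinylcyclopropane takes over; the metal may also cleave the more substituted cyclopropane bond C9–C8 and put the methyl group on the wrong ring carbon. Fallback: the cyclohexene ring is closed directly by a Diels–Alder reaction, setting out from 7 and coming back at 18 (steps 8–13 are then not needed). Finkelstein exchange (NaI, acetone) should turn 7 into the iodo aldehyde F1, and a samarium diiodide Barbier cyclisation (SmI2, HMPA, THF) should close the cyclohexanol F2. Dess–Martin oxidation should give the ketone F3, and KHMDS/PhNTf2 the enol triflate F4 (only C10 can enolise). Stille coupling with tributyl(vinyl)stannane (Pd(PPh3)4, LiCl) should give the diene F5. A Diels–Alder reaction of F5 with (E)-2-methylbut-2-enal, catalysed by a chiral oxazaborolidinium triflimide, should then give 18: the formyl-bearing carbon bonds to the substituted diene terminus C10, the aldehyde is exo (so C17 and C20 are cis and C11 is cis to H-10), and the face is chosen by the catalyst enantiomer.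

2. Step 12. The peracid may attack C5=C6 as well, or both double bonds, or the wrong face of C9=C11. Fallback: a bulkier, cis-specific oxidant followed by stereoretentive epoxide formation, setting out from 16 and coming back at 17. Osmium-catalysed dihydroxylation (K2OsO4, NMO, acetone/H2O) should give the cis-9,11-diol F6 from the face of H-8 and H-10. Trimethyl orthoacetate/PPTS and then acetyl bromide should give the bromo acetate F7 (bromide enters C11 with inversion). K2CO3 in MeOH should close F7 to 17 with a second inversion, so the configuration is retained overall.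

3. Step 16. The hindered neopentyl aldehyde may not condense with the β-branched ylide before the ylide decomposes or attacks its own ester. Fallback: the chain is built by cross-coupling and C13 is set by asymmetric conjugate reduction, setting out from 18 and coming back at 24 (steps 14, 15 and 17 are then not needed). Methylenation with the small ylide Ph3P=CH2 should give the vinyl compound F8. 9-BBN should add only to the terminal double bond to give the borane F9 (used directly), and Suzuki–Miyaura coupling with methyl (Z)-3-iodobut-2-enoate (Pd(dppf)Cl2, Cs2CO3, DMF/H2O) should give the (Z)-enoate F10. Copper hydride-catalysed asymmetric 1,4-reduction (Cu(OAc)2, chiral bisphosphine chosen for the 13R product, polymethylhydrosiloxane, t-BuOH) should then give 24.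

**Further compounds**

F1 | step 11 | (2S)-2-{[(tert-butyldimethylsilyl)oxy]methyl}-6-iodo-2-methylhexanal | O=C[C@](C)(CO[Si](C)(C)C(C)(C)C)CCCCI
F2 | step 11 | (2S)-2-{[(tert-butyldimethylsilyl)oxy]methyl}-2-methylcyclohexan-1-ol (both C1 epimers) | OC1CCCC[C@@]1(C)CO[Si](C)(C)C(C)(C)C
F3 | step 11 | (2S)-2-{[(tert-butyldimethylsilyl)oxy]methyl}-2-methylcyclohexan-1-one | O=C1CCCC[C@@]1(C)CO[Si](C)(C)C(C)(C)C
F4 | step 11 | (6S)-6-{[(tert-butyldimethylsilyl)oxy]methyl}-6-methylcyclohex-1-en-1-yl trifluoromethanesulfonate | FC(F)(F)S(=O)(=O)OC1=CCCC[C@@]1(C)CO[Si](C)(C)C(C)(C)C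
F5 | step 11 | tert-butyl{[(1R)-2-ethenyl-1-methylcyclohex-2-en-1-yl]methoxy}dimethylsilane | C=CC1=CCCC[C@@]1(C)CO[Si](C)(C)C(C)(C)C
F6 | step 12 | cis-9,11-diol of 16, both hydroxyls on the face of H-8 and H-10 | CC(C)(C)[Si](C)(C)OC[C@]1(C)CCC[C@H]2[C@H](O)[C@@](O)(C)[C@@H](C)CC=C12
F7 | step 12 | 9-acetoxy-11-bromo derivative of 16, bromine trans to the acetoxy group | CC(C)(C)[Si](C)(C)OC[C@]1(C)CCC[C@H]2[C@@H](Br)[C@@](OC(C)=O)(C)[C@@H](C)CC=C12
F8 | step 16 | tert-butyl{[(1R,5R,6S,8aS)-5-ethenyl-1,5,6-trimethyl-1,2,3,5,6,7,8,8a-octahydronaphthalen-1-yl... (the 9-vinyl compound from 18, configuration as in 18)]methoxy}dimethylsilane | CC(C)(C)[Si](C)(C)OC[C@]1(C)CCC[C@@H]2C1=CC[C@H](C)[C@@]2(C)C=C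
F9 | step 16 | B-alkyl-9-borabicyclo[3.3.1]nonane from F8 (boron on C12) | CC(C)(C)[Si](C)(C)OC[C@]1(C)CCC[C@@H]2C1=CC[C@H](C)[C@@]2(C)CCB3C4CCCC3CCC4
F10 | step 16 | methyl (2Z)-5-[decalin unit of 24]-3-methylpent-2-enoate | CC(C)(C)[Si](C)(C)OC[C@]1(C)CCC[C@@H]2C1=CC[C@H](C)[C@@]2(C)CC/C(C)=C\C(=O)OC
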